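**Retrosynthetic overview**
1. Feature: ring A, the benzene ring of the coumarin, has four neighbouring substituents. These are C4 on C4a, O1 on C8a, the acyl carbon C1' on C8 and OMe on C7. C8 sits between two oxygen-bearing carbons and only C5 and C6 carry hydrogen, which is the pattern produced when a vinylketene joins a 1-methoxyalkyne.
2. Late disconnections: the senecioate C–O bond at O2' (made last); the C1' ketone back to a TES-protected carbinol beside the chiral-pool C2'–OTBS group; ring B (the pyranone) back to a salicylaldehyde by Wittig olefination–lactonisation.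
3. Key disconnection: ring A is cut at C8a–C8, C6–C7 and C4a–C8a. This gives the vinylketene O=C=CH–CH=CH–CH(OMe)2 (photo-Wolff product of a diazo enone) and a chiral 1-methoxyalkyne.
4. Fragments: the alkyne comes from (R)-2-hydroxy-3-methylbutanoic acid, the only source of the C2' centre, and lithium methoxyacetylide. The diazo enone comes from 2,2-dimethoxyacetaldehyde by Wittig reaction and detrifluoroacetylative diazo transfer, because diazomethane would add as a dipole across the C=C of an enoyl chloride.
5. Ring order: ring A first (step 8), ring B second (step 10).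

Key step: step 8

Assumption: the carbinol carbon C3 of the alkyne (later C1') is carried as a mixture of epimers and is written without a descriptor, because step 12 turns it into the ketone carbon.

**Step 1**
Reactants: 1 (R)-2-hydroxy-3-methylbutanoic acid
Product: 2 methyl (R)-2-hydroxy-3-methylbutanoate
Conditions: MeOH, H2SO4 (cat.), reflux
Reagents that add atoms: methanol, CO
Why: Fischer esterification is an acid-catalysed acyl substitution at C1 only, so no bond of the C2 stereocentre is touched and the (R) configuration carries over.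

**Step 2**
Reactants: 2 methyl (R)-2-hydroxy-3-methylbutanoate
Product: 3 methyl (R)-2-(tert-butyldimethylsilyloxy)-3-methylbutanoate
Conditions: TBSCl, imidazole, DMF, rt
Reagents that add atoms: tert-butyldimethylsilyl chloride, CC(C)(C)[Si](C)(C)Cl
Why: Imidazole-promoted silylation of a secondary alcohol forms only an O–Si bond and gives a TBS ether that should survive hydride, acetylide, light, heat and mild acid.

**Step 3**
Reactants: 3 methyl (R)-2-(tert-butyldimethylsilyloxy)-3-methylbutanoate
Product: 5 (R)-2-(tert-butyldimethylsilyloxy)-3-methylbutanal, via aluminium hemiacetal 4 (not isolated)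
Conditions: i-Bu2AlH (1.1 equiv), CH2Cl2, −78 °C; aq. potassium sodium tartrate
Reagents that add atoms: diisobutylaluminium hydride, CC(C)C[AlH]CC(C)C (atoms kept only in 4)
Why: Partial ester reduction with i-Bu2AlH stops at 4, which persists at −78 °C and releases the aldehyde only on work-up; 5 is used at once so that its α-centre does not epimerise.

**Step 4**
Reactants: 5 (R)-2-(tert-butyldimethylsilyloxy)-3-methylbutanal; 6 chloroacetaldehyde dimethyl acetal
Product: 8 (4R)-4-(tert-butyldimethylsilyloxy)-1-methoxy-5-methylhex-1-yn-3-ol (mixture at C3), via lithium methoxyacetylide 7 (not isolated)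
Conditions: Et2NH, n-BuLi (3 equiv per 6), THF, 0 °C; 6, 0 °C; then 5, −78 °C; H2O quench
Reagents that add atoms: n-butyllithium, [Li]CCCC (its lithium stands only in 7)
Why: The lithium amide causes a twofold β-elimination from 6 (MeOH, then HCl) and deprotonates the methoxyacetylene formed, and the acetylide adds 1,2 to the aldehyde faster than it enolises it at −78 °C; the new C3 centre is only weakly biased (Felkin–Anh) and needs no control because step 12 removes it.

**Step 5**
Reactants: 8 (4R)-4-(tert-butyldimethylsilyloxy)-1-methoxy-5-methylhex-1-yn-3-ol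
Product: 9 (4R)-4-(tert-butyldimethylsilyloxy)-1-methoxy-5-methyl-3-(triethylsilyloxy)hex-1-yne (mixture at C3)
Conditions: TESCl, imidazole, CH2Cl2, 0 °C to rt; chromatography on Et3N-deactivated silica
Reagents that add atoms: chlorotriethylsilane, CC[Si](Cl)(CC)CC
Why: Silylation under basic conditions caps the propargylic alcohol before acid can trigger a Meyer–Schuster rearrangement of the hydroxy ynol ether, and TES is chosen because it can later be removed beside the TBS ether.

**Step 6**
Reactants: 10 2,2-dimethoxyacetaldehyde (commercial aqueous solution); 11 1-(triphenylphosphoranylidene)propan-2-one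
Product: 12 (E)-5,5-dimethoxypent-3-en-2-one
Conditions: CH2Cl2, rt
Reagents that add atoms: none
Why: Wittig olefination with a ketone-stabilised ylide tolerates water and is inherently (E)-selective.

**Step 7**
Reactants: 12 (E)-5,5-dimethoxypent-3-en-2-one
Product: 14 (E)-1-diazo-5,5-dimethoxypent-3-en-2-one, via trifluoroacetyl diketone 13 (not isolated)
Conditions: LiN(SiMe3)2, THF, −78 °C; CF3CO2CH2CF3, −78 °C; brief cold 5% aq. HCl wash; then MsN3, Et3N, H2O (1 equiv), MeCN, rt
Reagents that add atoms: 2,2,2-trifluoroethyl trifluoroacetate, FC(F)(F)COC(=O)C(F)(F)F (atoms kept only in 13); methanesulfonyl azide, CS(=O)(=O)N=[N+]=[N-]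
Why: In this detrifluoroacetylative diazo transfer, kinetic deprotonation at the methyl group and trifluoroacetylation give the activated 1,3-diketone 13, which takes the diazo group from MsN3 and loses the trifluoroacetyl group, so diazomethane and pyrazoline formation at the electron-poor C=C are avoided.

**Step 8**
Reactants: 9 (4R)-4-(tert-butyldimethylsilyloxy)-1-methoxy-5-methyl-3-(triethylsilyloxy)hex-1-yne; 14 (E)-1-diazo-5,5-dimethoxypent-3-en-2-one
Product: 19 6-(dimethoxymethyl)-3-methoxy-2-[(2R)-2-(tert-butyldimethylsilyloxy)-3-methyl-1-(triethylsilyloxy)butyl]phenol (mixture at C1'), via vinylketene 15 (not isolated), via 4-alkenylcyclobutenone 16 (not isolated), via dienylketene 17 (not isolated), via cyclohexadienone 18 (not isolated)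
Conditions: 14 (excess, in portions), hν (254 nm, low-pressure Hg lamps, quartz), ClCH2CH2Cl, rt; then reflux; crude 19 taken on directly
Reagents that add atoms: none
Why: Light expels N2 from 14 and the alkenyl group shifts (photochemical Wolff rearrangement) to give vinylketene 15, whose carbonyl carbon is attacked by the oxygen-free, nucleophilic C2 of ynol ether 9 while the ketene α-carbon bonds to the methoxy-bearing C1, a [2+2] cycloaddition that forms C8a–C8 and C6–C7 in cyclobutenone 16. Light or the final heating opens 16 by four-electron electrocyclic cleavage of its C(=O)–C4 bond to dienylketene 17, and ring A then closes by six-electron electrocyclisation between the ketene carbon and the acetal-bearing alkene terminus (C4a–C8a) to cyclohexadienone 18, which tautomerises to phenol 19. The closest known reaction type is the Danheiser benzannulation in its second-generation form, where photo-Wolff-derived vinylketenes are combined with alkoxy- and siloxyalkynes. No lasting stereocentre is created: the sp3 carbons of 16 and 18 vanish on aromatisation, C1' stays a mixture, and the C2' silyl ether is a spectator under these neutral conditions. The step needs regioselectivity in the [2+2] event, and donation from the methoxy oxygen onto the remote alkyne carbon secures it, placing the side chain between OH and OMe and the acetal carbon ortho to OH. A methyl ynol ether has no β-hydrogen for retro-ene loss of an alkene on heating, and surplus 14 compensates for ketene lost by dimerisation.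

**Step 9**
Reactants: 19 6-(dimethoxymethyl)-3-methoxy-2-[(2R)-2-(tert-butyldimethylsilyloxy)-3-methyl-1-(triethylsilyloxy)butyl]phenol
Product: 20 2-hydroxy-4-methoxy-3-[(2R)-2-(tert-butyldimethylsilyloxy)-3-methyl-1-(triethylsilyloxy)butyl]benzaldehyde (mixture at C1')
Conditions: SiO2, 10% aq. oxalic acid (cat.), CH2Cl2, rt
Reagents that add atoms: water, O
Why: Acid-catalysed acetal hydrolysis is very fast here because the oxocarbenium ion is stabilised by the ortho hydroxyl and the para methoxy group, so wet acidic silica should suffice and both silyl ethers should remain.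

**Step 10**
Reactants: 20 2-hydroxy-4-methoxy-3-[(2R)-2-(tert-butyldimethylsilyloxy)-3-methyl-1-(triethylsilyloxy)butyl]benzaldehyde; 21 ethyl (triphenylphosphoranylidene)acetate
Product: 24 8-[(2R)-2-(tert-butyldimethylsilyloxy)-3-methyl-1-(triethylsilyloxy)butyl]-7-methoxycoumarin (mixture at C1'), via E-cinnamate 22 (not isolated), via Z-cinnamate 23 (not isolated)
Conditions: PhNEt2, reflux (ca. 215 °C)
Reagents that add atoms: none
Why: Wittig olefination with the ester-stabilised ylide gives mainly 22, which equilibrates with 23 at the boiling point of the amine solvent, and 23 is drained by lactonisation (6-exo-trig acyl substitution by the phenol), which closes ring B.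

**Step 11**
Reactants: 24 8-[(2R)-2-(tert-butyldimethylsilyloxy)-3-methyl-1-(triethylsilyloxy)butyl]-7-methoxycoumarin
Product: 25 8-[(2R)-2-(tert-butyldimethylsilyloxy)-1-hydroxy-3-methylbutyl]-7-methoxycoumarin (mixture at C1')
Conditions: HF·pyridine, pyridine, THF, 0 °C
Reagents that add atoms: none
Why: Selective desilylation relies on the much faster cleavage of a triethylsilyl than of a tert-butyldimethylsilyl ether, and the pyridine buffer suppresses ionisation at the benzylic carbon and silyl migration.

**Step 12**
Reactants: 25 8-[(2R)-2-(tert-butyldimethylsilyloxy)-1-hydroxy-3-methylbutyl]-7-methoxycoumarin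
Product: 26 8-[(2R)-2-(tert-butyldimethylsilyloxy)-3-methylbutanoyl]-7-methoxycoumarin
Conditions: Dess–Martin periodinane, CH2Cl2, 0 °C to rt
Reagents that add atoms: none
Why: Dess–Martin oxidation works on hindered secondary benzylic alcohols without base, merges both C1' epimers into one ketone and should not enolise the adjacent C2' centre.

**Step 13**
Reactants: 26 8-[(2R)-2-(tert-butyldimethylsilyloxy)-3-methylbutanoyl]-7-methoxycoumarin
Product: 27 8-[(2R)-2-hydroxy-3-methylbutanoyl]-7-methoxycoumarin
Conditions: 48% aq. HF, MeCN, 0 °C to rt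
Reagents that add atoms: none
Why: Acidic fluoride desilylation frees the C2' hydroxyl without base, so neither enolisation of the α-hydroxy ketone (epimerisation, acyloin shift) nor opening of the lactone is expected.

**Step 14**
Reactants: 27 8-[(2R)-2-hydroxy-3-methylbutanoyl]-7-methoxycoumarin; 28 3-methylbut-2-enoic acid
Product: 30 (2R)-1-(7-methoxy-2-oxo-2H-chromen-8-yl)-3-methyl-1-oxobutan-2-yl 3-methylbut-2-enoate (CNP0295407.1), via O-acylisourea 29 (not isolated)
Conditions: DCC, DMAP (cat.), CH2Cl2, 0 °C to rt
Reagents that add atoms: N,N'-dicyclohexylcarbodiimide, C(=NC1CCCCC1)=NC1CCCCC1 (atoms kept only in 29)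
Why: Steglich esterification acylates the oxygen only, so the C2' configuration is retained, and catalytic DMAP at low temperature with no other amine base limits enolisation of the hindered, twisted aryl ketone and deconjugation of the senecioyl group.

**Compound list**
1 | (R)-2-hydroxy-3-methylbutanoic acid | OC(=O)[C@H](O)C(C)C | starting material
2 | methyl (R)-2-hydroxy-3-methylbutanoate | COC(=O)[C@H](O)C(C)C | intermediate
3 | methyl (R)-2-(tert-butyldimethylsilyloxy)-3-methylbutanoate | COC(=O)[C@H](O[Si](C)(C)C(C)(C)C)C(C)C | intermediate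
4 | diisobutylaluminium hemiacetal of 3 (not isolated) | COC(O[Al](CC(C)C)CC(C)C)[C@H](O[Si](C)(C)C(C)(C)C)C(C)C | intermediate
5 | (R)-2-(tert-butyldimethylsilyloxy)-3-methylbutanal | O=C[C@H](O[Si](C)(C)C(C)(C)C)C(C)C | intermediate
6 | chloroacetaldehyde dimethyl acetal | COC(CCl)OC | starting material
7 | lithium methoxyacetylide (not isolated) | COC#C[Li] | intermediate
8 | (4R)-4-(tert-butyldimethylsilyloxy)-1-methoxy-5-methylhex-1-yn-3-ol (mixture at C3) | COC#CC(O)[C@H](O[Si](C)(C)C(C)(C)C)C(C)C | intermediate
9 | (4R)-4-(tert-butyldimethylsilyloxy)-1-methoxy-5-methyl-3-(triethylsilyloxy)hex-1-yne (mixture at C3) | COC#CC(O[Si](CC)(CC)CC)[C@H](O[Si](C)(C)C(C)(C)C)C(C)C | intermediate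
10 | 2,2-dimethoxyacetaldehyde | COC(OC)C=O | starting material
11 | 1-(triphenylphosphoranylidene)propan-2-one | CC(=O)C=P(c1ccccc1)(c1ccccc1)c1ccccc1 | starting material
12 | (E)-5,5-dimethoxypent-3-en-2-one | CC(=O)/C=C/C(OC)OC | intermediate
13 | (E)-1,1,1-trifluoro-7,7-dimethoxyhept-5-ene-2,4-dione (not isolated) | O=C(CC(=O)C(F)(F)F)/C=C/C(OC)OC | intermediate
14 | (E)-1-diazo-5,5-dimethoxypent-3-en-2-one | [N-]=[N+]=CC(=O)/C=C/C(OC)OC | intermediate
15 | (E)-5,5-dimethoxypenta-1,3-dien-1-one, the vinylketene (not isolated) | O=C=C/C=C/C(OC)OC | intermediate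
16 | 4-[(E)-3,3-dimethoxyprop-1-enyl]-3-methoxy-2-[(2R)-2-(tert-butyldimethylsilyloxy)-3-methyl-1-(triethylsilyloxy)butyl]cyclobut-2-en-1-one (not isolated) | O=C1C(C(O[Si](CC)(CC)CC)[C@H](O[Si](C)(C)C(C)(C)C)C(C)C)=C(OC)C1/C=C/C(OC)OC | intermediate
17 | (3E,5E)-3,7,7-trimethoxy-2-[(2R)-2-(tert-butyldimethylsilyloxy)-3-methyl-1-(triethylsilyloxy)butyl]hepta-1,3,5-trien-1-one, ketene carbon chain and C5 cis across C3=C4 (not isolated) | O=C=C(C(O[Si](CC)(CC)CC)[C@H](O[Si](C)(C)C(C)(C)C)C(C)C)/C(OC)=C\C=C\C(OC)OC | intermediate
18 | 6-(dimethoxymethyl)-3-methoxy-2-[(2R)-2-(tert-butyldimethylsilyloxy)-3-methyl-1-(triethylsilyloxy)butyl]cyclohexa-2,4-dien-1-one (not isolated) | O=C1C(C(O[Si](CC)(CC)CC)[C@H](O[Si](C)(C)C(C)(C)C)C(C)C)=C(OC)C=CC1C(OC)OC | intermediate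
19 | 6-(dimethoxymethyl)-3-methoxy-2-[(2R)-2-(tert-butyldimethylsilyloxy)-3-methyl-1-(triethylsilyloxy)butyl]phenol (mixture at C1') | COc1ccc(C(OC)OC)c(O)c1C(O[Si](CC)(CC)CC)[C@H](O[Si](C)(C)C(C)(C)C)C(C)C | intermediate
20 | 2-hydroxy-4-methoxy-3-[(2R)-2-(tert-butyldimethylsilyloxy)-3-methyl-1-(triethylsilyloxy)butyl]benzaldehyde (mixture at C1') | COc1ccc(C=O)c(O)c1C(O[Si](CC)(CC)CC)[C@H](O[Si](C)(C)C(C)(C)C)C(C)C | intermediate
21 | ethyl (triphenylphosphoranylidene)acetate | CCOC(=O)C=P(c1ccccc1)(c1ccccc1)c1ccccc1 | starting material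
22 | ethyl (E)-3-{2-hydroxy-4-methoxy-3-[(2R)-2-(tert-butyldimethylsilyloxy)-3-methyl-1-(triethylsilyloxy)butyl]phenyl}acrylate (not isolated) | CCOC(=O)/C=C/c1ccc(OC)c(C(O[Si](CC)(CC)CC)[C@H](O[Si](C)(C)C(C)(C)C)C(C)C)c1O | intermediate
23 | ethyl (Z)-3-{2-hydroxy-4-methoxy-3-[(2R)-2-(tert-butyldimethylsilyloxy)-3-methyl-1-(triethylsilyloxy)butyl]phenyl}acrylate (not isolated) | CCOC(=O)/C=C\c1ccc(OC)c(C(O[Si](CC)(CC)CC)[C@H](O[Si](C)(C)C(C)(C)C)C(C)C)c1O | intermediate
24 | 8-[(2R)-2-(tert-butyldimethylsilyloxy)-3-methyl-1-(triethylsilyloxy)butyl]-7-methoxycoumarin (mixture at C1') | COc1ccc2ccc(=O)oc2c1C(O[Si](CC)(CC)CC)[C@H](O[Si](C)(C)C(C)(C)C)C(C)C | intermediate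
25 | 8-[(2R)-2-(tert-butyldimethylsilyloxy)-1-hydroxy-3-methylbutyl]-7-methoxycoumarin (mixture at C1') | COc1ccc2ccc(=O)oc2c1C(O)[C@H](O[Si](C)(C)C(C)(C)C)C(C)C | intermediate
26 | 8-[(2R)-2-(tert-butyldimethylsilyloxy)-3-methylbutanoyl]-7-methoxycoumarin | COc1ccc2ccc(=O)oc2c1C(=O)[C@H](O[Si](C)(C)C(C)(C)C)C(C)C | intermediate
27 | 8-[(2R)-2-hydroxy-3-methylbutanoyl]-7-methoxycoumarin | COc1ccc2ccc(=O)oc2c1C(=O)[C@H](O)C(C)C | intermediate
28 | 3-methylbut-2-enoic acid (senecioic acid) | CC(C)=CC(=O)O | starting material
29 | O-(3-methylbut-2-enoyl)-N,N'-dicyclohexylisourea (not isolated) | CC(C)=CC(=O)OC(=NC1CCCCC1)NC1CCCCC1 | intermediate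
30 | (2R)-1-(7-methoxy-2-oxo-2H-chromen-8-yl)-3-methyl-1-oxobutan-2-yl 3-methylbut-2-enoate | COc1ccc2ccc(=O)oc2c1C(=O)[C@H](OC(=O)C=C(C)C)C(C)C | target

**Step count**
Total step count: 14.
Longest linear sequence: 12 steps (steps 1–5, then 8–14).

**Steps most likely to fail**

Step 8.
- What may go wrong: the alkyne carbon that must capture the short-lived, monosubstituted vinylketene is shielded by the branched bis(silyloxy) chain. Capture may therefore be slower than ketene dimerisation, acylation of the phenol already formed, or photodegradation of both partners.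
- Fallback: ring A is bought instead of built. The fallback sets out from aldehyde 5 and comes back at 25. Commercial 7-hydroxycoumarin is iodinated at C8 with I2 and KI in aqueous NH3 to give 7-hydroxy-8-iodocoumarin F1. This is methylated with MeI and K2CO3 in acetone to 8-iodo-7-methoxycoumarin F2. Iodine–magnesium exchange with i-PrMgCl·LiCl in THF at −40 °C gives (7-methoxy-2-oxo-2H-chromen-8-yl)magnesium chloride F3, which adds to 5 at low temperature and should give 25 as C1' epimers after an NH4Cl quench. Steps 12–14 then follow unchanged.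

Step 10.
- What may go wrong: E-to-Z equilibration of the cinnamate may stay incomplete, or silyl groups may be lost or migrate above 200 °C.
- Fallback: the olefination is made intramolecular, so the ring enforces the cis alkene at room temperature. The fallback sets out from 20 and comes back at 24. The phenol is acylated with bromoacetyl bromide and pyridine in CH2Cl2 at 0 °C to the 2-formylaryl bromoacetate F4. PPh3 converts this into the phosphonium bromide F5. Stirring with aqueous NaHCO3 gives the ester-stabilised ylide F6, which closes ring B by intramolecular Wittig reaction onto the neighbouring aldehyde and should deliver 24.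

Step 11.
- What may go wrong: discrimination between the two hindered secondary silyl ethers may be lost, or the electron-rich benzylic carbon may ionise during cleavage.
- Fallback: chemoselective oxidation replaces protecting-group differentiation. The fallback sets out from 24 and comes back at 27. Both silyl groups are removed with 48% aq. HF in MeCN to give 8-[(2R)-1,2-dihydroxy-3-methylbutyl]-7-methoxycoumarin F7. Only the benzylic carbinol is then oxidised with activated MnO2 in CH2Cl2, which uses the benzylic activation of C1' over the aliphatic C2' alcohol. This should give 27 directly and bypass 25 and 26.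

**Further compounds**
F1 | step 8 | 7-hydroxy-8-iodocoumarin | Oc1ccc2ccc(=O)oc2c1I
F2 | step 8 | 8-iodo-7-methoxycoumarin | COc1ccc2ccc(=O)oc2c1I
F3 | step 8 | (7-methoxy-2-oxo-2H-chromen-8-yl)magnesium chloride | COc1ccc2ccc(=O)oc2c1[Mg]Cl
F4 | step 10 | 6-formyl-3-methoxy-2-[(2R)-2-(tert-butyldimethylsilyloxy)-3-methyl-1-(triethylsilyloxy)butyl]phenyl bromoacetate | COc1ccc(C=O)c(OC(=O)CBr)c1C(O[Si](CC)(CC)CC)[C@H](O[Si](C)(C)C(C)(C)C)C(C)C
F5 | step 10 | triphenylphosphonium bromide derived from F4 | COc1ccc(C=O)c(OC(=O)C[P+](c2ccccc2)(c2ccccc2)c2ccccc2)c1C(O[Si](CC)(CC)CC)[C@H](O[Si](C)(C)C(C)(C)C)C(C)C.[Br-]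
F6 | step 10 | aryl (triphenylphosphoranylidene)acetate derived from F5 | COc1ccc(C=O)c(OC(=O)C=P(c2ccccc2)(c2ccccc2)c2ccccc2)c1C(O[Si](CC)(CC)CC)[C@H](O[Si](C)(C)C(C)(C)C)C(C)C
F7 | step 11 | 8-[(2R)-1,2-dihydroxy-3-methylbutyl]-7-methoxycoumarin (mixture at C1') | COc1ccc2ccc(=O)oc2c1C(O)[C@H](O)C(C)C
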